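The pyranone ring is opened at O1–C8a. O1 joins ring-A carbon C8a to C2, a carboxyl-level carbon that also carries the exocyclic 4-hydroxyphenoxy group. The unit O1–C2=C3–C4=O is therefore the enol form of an aryl β-keto ester, and its ester carbonyl oxygen can be arylated by an ortho C–Br carbon of ring A. One copper-catalysed intramolecular O-arylation closes the heterocycle and delivers the complete 2-aryloxychromone with all three phenolic oxygens masked. The precursor is the 4-(triisopropylsilyloxy)phenyl ester of 3-[2,4-bis(benzyloxy)-6-bromophenyl]-3-oxopropanoic acid. Hydrogenolysis, chelation-controlled 7-O-prenylation and desilylation finish the route.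

Key step: step 7

Remarks on the chemistry:
- The target has no stereogenic element, so no step has to control configuration.
- C2 is at the carboxylic acid (ketene acetal) oxidation level: two bonds to oxygen and a double bond to C3.
- Both ring-A oxygens are benzyl ethers, so no phenoxide can attack the aryl ester, and both are removed in one neutral operation.
- The distal phenol carries a TIPS group, so after hydrogenolysis only the 5-OH and 7-OH are free and the prenylation has a single competent site.
- Bromide is kept as the leaving group because it sits ortho to the acyl group and meta to both ether donors.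

Step 1
Reactants: 1 5-bromoresorcinol
Product: 2 1,3-bis(benzyloxy)-5-bromobenzene
Conditions: BnBr (2.2 equiv), K2CO3, DMF, 60 °C
Reagents that add atoms: benzyl bromide, BrCc1ccccc1
Why: Williamson ether synthesis, in which both phenoxides displace the benzylic bromide by SN2 while the aryl bromide is inert.

Step 2
Reactants: 2 1,3-bis(benzyloxy)-5-bromobenzene
Product: 4 2,4-bis(benzyloxy)-6-bromobenzaldehyde, via aryl iminium chloride 3 (not isolated)
Conditions: POCl3, DMF, 0 → 80 °C; then H2O
Reagents that add atoms: N,N-dimethylformamide, CN(C)C=O; water, O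
Why: Vilsmeier–Haack formylation, in which the chloroiminium electrophile should attack one of the two equivalent carbons next to bromine (para to one ether, ortho to the other) in preference to the single crowded carbon between the two ethers, and water then hydrolyses iminium salt 3; any minor isomer is removed by crystallisation.

Step 3
Reactants: 4 2,4-bis(benzyloxy)-6-bromobenzaldehyde
Product: 5 2,4-bis(benzyloxy)-6-bromobenzoic acid
Conditions: NaClO2, NaH2PO4, 2-methyl-2-butene, t-BuOH/THF/H2O, rt
Reagents that add atoms: sodium chlorite, [Na+].[O-]Cl=O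
Why: Pinnick oxidation, in which chlorous acid adds to the aldehyde and fragments to the acid while the alkene scavenger intercepts hypochlorous acid so the electron-rich ring is not chlorinated.

Step 4
Reactants: 5 2,4-bis(benzyloxy)-6-bromobenzoic acid; 6 Meldrum's acid (2,2-dimethyl-1,3-dioxane-4,6-dione)
Product: 8 5-{[2,4-bis(benzyloxy)-6-bromophenyl](hydroxy)methylidene}-2,2-dimethyl-1,3-dioxane-4,6-dione, via aroyl chloride 7 (not isolated)
Conditions: (COCl)2, cat. DMF, CH2Cl2, 0 °C → rt, evaporate; then 6, DMAP (2.2 equiv), CH2Cl2, 0 °C → rt; cold dilute HCl wash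
Reagents that add atoms: none
Why: C-acylation of Meldrum's acid, in which DMAP turns the hindered aroyl chloride into a reactive N-acylpyridinium salt that is captured by the Meldrum's acid anion to give the stable enolised acyl derivative.

Step 5
Reactants: 9 hydroquinone
Product: 10 4-(triisopropylsilyloxy)phenol
Conditions: TIPSCl (1 equiv), imidazole, 9 (3 equiv), DMF, 0 °C → rt
Reagents that add atoms: triisopropylsilyl chloride, CC(C)[Si](Cl)(C(C)C)C(C)C
Why: Imidazole-promoted O-silylation of a symmetric diol used in excess, so that monosilylation dominates and the surplus hydroquinone is washed out with water.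

Step 6
Reactants: 8 5-{[2,4-bis(benzyloxy)-6-bromophenyl](hydroxy)methylidene}-2,2-dimethyl-1,3-dioxane-4,6-dione; 10 4-(triisopropylsilyloxy)phenol
Product: 12 4-(triisopropylsilyloxy)phenyl 3-[2,4-bis(benzyloxy)-6-bromophenyl]-3-oxopropanoate, via aroylketene 11 (not isolated)
Conditions: 10 (1.2 equiv), toluene, 110 °C
Reagents that add atoms: none
Why: Acylketene trapping, in which thermal cycloreversion of the acyl Meldrum's acid expels acetone and CO2 to give aroylketene 11 and the phenol adds across the ketene under neutral conditions that leave silyl ether, benzyl ethers and aryl bromide untouched.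

Step 7
Reactants: 12 4-(triisopropylsilyloxy)phenyl 3-[2,4-bis(benzyloxy)-6-bromophenyl]-3-oxopropanoate
Product: 13 5,7-bis(benzyloxy)-2-[4-(triisopropylsilyloxy)phenoxy]chromen-4-one
Conditions: CuI (10 mol%), 1,10-phenanthroline (20 mol%), K3PO4 (2 equiv), 4 Å MS, anhydrous 1,4-dioxane, 85 °C, Ar
Reagents that add atoms: none
Why: K3PO4 removes a doubly activated C3 proton of 12, the delocalised enolate binds Cu(I)(phen) through the ester-derived oxygen, the ortho C–Br bond (activated by the adjacent acyl group) undergoes oxidative addition, and C–O reductive elimination from the seven-membered aryl–Cu(III) enolate chelate forms O1–C8a. The closest known reaction type is the intramolecular Ullmann-type enolate O-arylation of 1-(2-haloaryl)-1,3-dicarbonyl compounds to 4H-chromen-4-ones. The only ring closed is the six-membered pyranone, formally a 6-exo-trig attack of oxygen on the bromine-bearing aryl carbon. No stereocentre is created. The step needs O- over C-arylation and ring closure over loss of aryloxide: attack through C3 or through the ketone oxygen would give a four-membered ring and is geometrically excluded, both ring-A oxygens are benzyl ethers so no phenoxide can lactonise onto the aryl ester to a 4-hydroxycoumarin, and a mild insoluble base in a dry non-nucleophilic medium means that an aroylketene/aryloxide pair formed by E1cB can only recombine to the enolate.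

Step 8
Reactants: 13 5,7-bis(benzyloxy)-2-[4-(triisopropylsilyloxy)phenoxy]chromen-4-one
Product: 14 5,7-dihydroxy-2-[4-(triisopropylsilyloxy)phenoxy]chromen-4-one
Conditions: H2 (1 atm), 10% Pd/C, EtOAc/THF, rt
Reagents that add atoms: none
Why: Catalytic hydrogenolysis of the two benzylic C–O bonds, with the reaction stopped once 13 is consumed; the donor-substituted conjugated C2=C3 bond, the aryl C–O bonds and the silyl ether are not expected to react at 1 atm.

Step 9
Reactants: 14 5,7-dihydroxy-2-[4-(triisopropylsilyloxy)phenoxy]chromen-4-one; 15 prenyl bromide (1-bromo-3-methylbut-2-ene)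
Product: 16 5-hydroxy-7-(3-methylbut-2-enyloxy)-2-[4-(triisopropylsilyloxy)phenoxy]chromen-4-one
Conditions: 15 (1.1 equiv), K2CO3 (1.2 equiv), acetone, rt → 40 °C
Reagents that add atoms: none
Why: Williamson etherification, in which carbonate ionises the vinylogous-acid 7-OH while the 5-OH is held in a hydrogen bond to the C4 carbonyl, so SN2 attack on the primary allylic bromide should occur at O7 only; the TIPS ether tolerates carbonate in acetone.

Step 10
Reactants: 16 5-hydroxy-7-(3-methylbut-2-enyloxy)-2-[4-(triisopropylsilyloxy)phenoxy]chromen-4-one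
Product: 17 5-hydroxy-2-(4-hydroxyphenoxy)-7-(3-methylbut-2-enyloxy)chromen-4-one
Conditions: TBAF (1.1 equiv), AcOH (1.1 equiv), THF, 0 °C
Reagents that add atoms: none
Why: Fluoride-induced Si–O cleavage driven by the strong Si–F bond, buffered with acetic acid so the liberated phenoxide is protonated at once and cannot add to the electrophilic C2; the prenyl ether and the chromone are inert.

Compound list
1 | 5-bromoresorcinol | Oc1cc(O)cc(Br)c1 | starting material
2 | 1,3-bis(benzyloxy)-5-bromobenzene | Brc1cc(OCc2ccccc2)cc(OCc2ccccc2)c1 | intermediate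
3 | N-{[2,4-bis(benzyloxy)-6-bromophenyl]methylidene}-N-methylmethanaminium chloride | C[N+](C)=Cc1c(Br)cc(OCc2ccccc2)cc1OCc1ccccc1.[Cl-] | intermediate (not isolated)
4 | 2,4-bis(benzyloxy)-6-bromobenzaldehyde | O=Cc1c(Br)cc(OCc2ccccc2)cc1OCc1ccccc1 | intermediate
5 | 2,4-bis(benzyloxy)-6-bromobenzoic acid | OC(=O)c1c(Br)cc(OCc2ccccc2)cc1OCc1ccccc1 | intermediate
6 | Meldrum's acid (2,2-dimethyl-1,3-dioxane-4,6-dione) | CC1(C)OC(=O)CC(=O)O1 | starting material
7 | 2,4-bis(benzyloxy)-6-bromobenzoyl chloride | O=C(Cl)c1c(Br)cc(OCc2ccccc2)cc1OCc1ccccc1 | intermediate (not isolated)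
8 | 5-{[2,4-bis(benzyloxy)-6-bromophenyl](hydroxy)methylidene}-2,2-dimethyl-1,3-dioxane-4,6-dione | CC1(C)OC(=O)C(=C(O)c2c(Br)cc(OCc3ccccc3)cc2OCc2ccccc2)C(=O)O1 | intermediate
9 | hydroquinone | Oc1ccc(O)cc1 | starting material
10 | 4-(triisopropylsilyloxy)phenol | CC(C)[Si](Oc1ccc(O)cc1)(C(C)C)C(C)C | intermediate
11 | 3-[2,4-bis(benzyloxy)-6-bromophenyl]-3-oxoprop-1-en-1-one (aroylketene) | O=C=CC(=O)c1c(Br)cc(OCc2ccccc2)cc1OCc1ccccc1 | intermediate (not isolated)
12 | 4-(triisopropylsilyloxy)phenyl 3-[2,4-bis(benzyloxy)-6-bromophenyl]-3-oxopropanoate | O=C(CC(=O)Oc1ccc(O[Si](C(C)C)(C(C)C)C(C)C)cc1)c1c(Br)cc(OCc2ccccc2)cc1OCc1ccccc1 | intermediate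
13 | 5,7-bis(benzyloxy)-2-[4-(triisopropylsilyloxy)phenoxy]chromen-4-one | O=c1cc(Oc2ccc(O[Si](C(C)C)(C(C)C)C(C)C)cc2)oc2cc(OCc3ccccc3)cc(OCc3ccccc3)c12 | intermediate
14 | 5,7-dihydroxy-2-[4-(triisopropylsilyloxy)phenoxy]chromen-4-one | O=c1cc(Oc2ccc(O[Si](C(C)C)(C(C)C)C(C)C)cc2)oc2cc(O)cc(O)c12 | intermediate
15 | prenyl bromide (1-bromo-3-methylbut-2-ene) | CC(C)=CCBr | starting material
16 | 5-hydroxy-7-(3-methylbut-2-enyloxy)-2-[4-(triisopropylsilyloxy)phenoxy]chromen-4-one | CC(C)=CCOc1cc(O)c2c(=O)cc(Oc3ccc(O[Si](C(C)C)(C(C)C)C(C)C)cc3)oc2c1 | intermediate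
17 | 5-hydroxy-2-(4-hydroxyphenoxy)-7-(3-methylbut-2-enyloxy)chromen-4-one | CC(C)=CCOc1cc(O)c2c(=O)cc(Oc3ccc(O)cc3)oc2c1 | target

Total step count: 10
Longest linear sequence: 9 steps (steps 1–4 and 6–10; step 5 is a one-step side branch)

Steps most likely to fail

1. Step 7. The enolate may shed the aryloxide by E1cB to the aroylketene and decompose, or oxidative addition into the C–Br bond may be too slow at a temperature the aryl ester tolerates. The fallback gives up ring closure by O-arylation and introduces the aryloxy group onto a preformed chromone by addition–elimination, all by established chemistry. It sets out from phenol 10 and returns to the route at 13. Commercial 1-[2,4-bis(benzyloxy)-6-hydroxyphenyl]ethanone F1 would be condensed with CS2 and KOtBu in THF to give 5,7-bis(benzyloxy)-4-hydroxy-2H-chromene-2-thione F2. S-Methylation (MeI, K2CO3, acetone) would give 5,7-bis(benzyloxy)-2-(methylsulfanyl)chromen-4-one F3, and mCPBA (2.2 equiv, CH2Cl2, 0 °C) would oxidise it to 5,7-bis(benzyloxy)-2-(methylsulfonyl)chromen-4-one F4. The sodium phenoxide of 10 (NaH, THF, 0 °C → rt) would then displace methanesulfinate at C2 to give 13.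

2. Step 4. C-acylation of Meldrum's acid by a benzoyl chloride with two ortho substituents may be slow, so that hydrolysis back to the acid or O-acylation takes over; the ketene trapping of step 6 depends on the same crowded acyl unit. The fallback builds the C3–C4 bond by enolate addition to the more accessible aldehyde carbonyl. It sets out from aldehyde 4, returns at 12, and bypasses steps 3, 4 and 6. Phenol 10 would be acetylated (Ac2O, pyridine) to 4-(triisopropylsilyloxy)phenyl acetate F5. Its lithium enolate (LDA, THF, −78 °C) would add to 4 and be quenched cold with AcOH, before the aldolate can lactonise, to give racemic 4-(triisopropylsilyloxy)phenyl 3-[2,4-bis(benzyloxy)-6-bromophenyl]-3-hydroxypropanoate F6. Dess–Martin oxidation (CH2Cl2, NaHCO3, rt) would then give 12.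

3. Step 9. The ambident phenoxide may be alkylated a second time at O5 or at C6/C8, or the base may erode the silyl ether and expose the distal phenol to alkylation. The fallback avoids base and phenoxide altogether: a Mitsunobu etherification of 14 with 3-methylbut-2-en-1-ol (PPh3, DIAD, THF, 0 °C). Only the acidic, non-chelated 7-OH should serve as pronucleophile. It sets out from 14, returns at 16, and makes no compound outside the list (F0).

Further compounds
F1 | step 7 | 1-[2,4-bis(benzyloxy)-6-hydroxyphenyl]ethanone | CC(=O)c1c(O)cc(OCc2ccccc2)cc1OCc1ccccc1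
F2 | step 7 | 5,7-bis(benzyloxy)-4-hydroxy-2H-chromene-2-thione | Oc1cc(=S)oc2cc(OCc3ccccc3)cc(OCc3ccccc3)c12
F3 | step 7 | 5,7-bis(benzyloxy)-2-(methylsulfanyl)chromen-4-one | CSc1cc(=O)c2c(OCc3ccccc3)cc(OCc3ccccc3)cc2o1
F4 | step 7 | 5,7-bis(benzyloxy)-2-(methylsulfonyl)chromen-4-one | CS(=O)(=O)c1cc(=O)c2c(OCc3ccccc3)cc(OCc3ccccc3)cc2o1
F5 | step 4 | 4-(triisopropylsilyloxy)phenyl acetate | CC(=O)Oc1ccc(O[Si](C(C)C)(C(C)C)C(C)C)cc1
F6 | step 4 | 4-(triisopropylsilyloxy)phenyl 3-[2,4-bis(benzyloxy)-6-bromophenyl]-3-hydroxypropanoate (racemic) | OC(CC(=O)Oc1ccc(O[Si](C(C)C)(C(C)C)C(C)C)cc1)c1c(Br)cc(OCc2ccccc2)cc1OCc1ccccc1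
F0 | step 9 | none | none
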